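| flask | G | X | E | temperature | remark | time |
|---|---|---|---|---|---|---|
| ash | 0.33 M | 0.165 M | 0.20 M | 105 °C | run made earlier |  |
| alder | 0.33 M | 0.165 M | 0.30 M | 122 °C | run made earlier |  |
| cedar | 0.33 M | 0.083 M | 0.396 M | 105 °C | run made earlier |  |
| delta | 0.33 M | 0.165 M | 0.396 M | 110 °C |  | 2.0 min |
| beta | 0.33 M | 0.165 M | 0.396 M |  | at 135 °C until 40 s, from then on at 110 °C | 2.0 min |
| zeta | 0.33 M | 0.165 M | 0.396 M | 135 °C |  | 2.0 min |

| run | time / s | Z / % |
|---|---|---|
| ash | 10.0 | 1.5 |
| ash | 15.0 | 1.7 |
| ash | 25.0 | 2.8 |
| ash | 40.0 | 5.3 |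
| ash | 80.0 | 9.3 |
| alder | 10.0 | 1.5 |
| alder | 15.0 | 2.6 |
| alder | 20.0 | 2.9 |
| alder | 30.0 | 5.1 |
| alder | 40.0 | 7.3 |
| cedar | 10.0 | 1.8 |
| cedar | 20.0 | 2.7 |
| cedar | 40.0 | 5.8 |
| cedar | 80.0 | 10.5 |

(scatter of a reading: 0.3 percentage points)

- as a solid, counted per litre of solution: E
- at the start none of E is in solution

* the best flask by amount of Z, in percent of the G charged; "all alike" if 1.5 percentage points covers them all (delta / beta / zeta / all alike)
* amount of Z at the end, in percent of the G charged, delta
* amount of Z at the end, in percent of the G charged, beta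
* amount of Z at the end, in percent of the G charged, zeta

1. The time of reading, 2.0 min, is 1.50 times the time of the last reading of ash, 80.0 s, so my decision on the next flasks hung on how Z bends with time.

2. The ash readings gave me 0.811 between 40.0 s and 80.0 s for n, the bend exponent (the order in time): the logarithm of the ratio of two Z readings over the logarithm of the ratio of their times. At 1, Z grows in step with time; at zero, Z has stopped.

3. Cedar, read between the same times, gave me 0.856, close to ash for readings that each scatter by 0.3 percentage points.

4. Delta has the X of ash and the E of cedar, so I carried both last readings forward to 2.0 min. This gave 12.9% from ash and 14.9% from cedar. I made no correction for 110 °C against 105 °C, and I committed to that range for delta.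

5. The readings of alder end at 40.0 s, and the exponent they gave from 20.0 s was 1.33, so they showed no bend. I therefore gave beta and zeta no number of my own and left their ranking open.

6. I kept the reading at 2.0 min, took delta as the base, and ran beta and zeta to test the heat.

7. The forecast gave 19% for delta, 21% for beta and 25% for zeta, with zeta best: “Zeta is the tentative best, though the flasks may differ only modestly.” Its delta stands above my range.

Delta gave 13.0%, beta 13.1% and zeta 12.6%, a spread of 0.50 points inside 1.5 points, so the verdict is all alike.

    G + L ⇌ Z (K = 15.0 /M, k = 0.271 /M/s, Ea = 55.0 kJ/mol, ΔH = 11.0 kJ/mol)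
    L → D (k = 0.0211 /s, Ea = 105 kJ/mol)
    X + L ⇌ J (K = 39.0 /M, k = 0.771 /M/s, Ea = 57.0 kJ/mol, ΔH = −45.0 kJ/mol)
    E ⇌ L, rate k4*(cs4 - [L]) while solid is left; crystals form when [L] > cs4 (solubility = 16.0 mM, k = 0.174 /s)
    (constants at 110 °C)

Zeta led delta at 1.00 min, with 9.91% against 8.15%, yet ended lower. From 1.00 min to 2.0 min, n was 0.351 for zeta and 0.673 for delta, so zeta bent harder, and both lay below the 0.811 read from ash at earlier times. Carrying 0.811 from delta's 13.0% to 5.0 min gives 27.3%, but delta read at that time held 17.2%, an exponent of 0.306.

The data are simulated for substances that don't exist; the scatter is artificial.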